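(The earlier runs and the new flask are calculated on assumed constants, noise included.)

Start from a small charge of capture agent, 0.180 M in the new flask, and turn the settings one at a time, reading each against the two earlier runs before you commit to a number.

| flask | substrate | partner | capture agent | remark | time |
|---|---|---|---|---|---|
| beta | 1.8 M (in portions, 4) | 1.71 M | 0.25 M | run made earlier; portions every 2.0 h |  |
| eta | 1.8 M (in portions, 4) | 1.71 M | 0.40 M | run made earlier; portions every 2.0 h |  |
| flask | 1.8 M (in portions, 4) | 1.71 M | 0.180 M | the portions of substrate follow each other after 2.0 h, the first at the start | 10 d |

| run | time / d | substrate / % | target / % | open intermediate / % |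
|---|---|---|---|---|
| beta | 0.500 | 0 | 28 | 65 |
| beta | 0.833 | 0 | 36 | 55 |
| beta | 1.04 | 0 | 39 | 49 |
| beta | 1.67 | 1 | 44 | 41 |
| beta | 2.50 | 0 | 47 | 41 |
| beta | 4.00 | 1 | 47 | 36 |
| beta | 6.00 | 1 | 50 | 37 |
| eta | 0.833 | 0 | 35 | 49 |
| eta | 1.67 | 0 | 41 | 36 |
| eta | 2.50 | 1 | 44 | 35 |
| eta | 3.00 | 1 | 47 | 33 |
| eta | 4.00 | 0 | 44 | 29 |
| eta | 5.00 | 0 | 47 | 31 |
| eta | 6.00 | 0 | 48 | 33 |

(readings scatter by 1.5 percentage points)

- the earlier runs were read with a standard deviation of 1.5 percentage points
- the reaction counts as stopped when no species that holds the substrate changes by six tenths of a point or more over the second half of the time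

- which holds at 10 d: what has brought the reaction to rest, or that it has not come to rest (it is still moving / all of the substrate has reacted)
- part of the substrate gone at 10 d
- the target standing at 10 d, as a percentage of the substrate charged
- the open intermediate standing at 10 d, as a percentage of the substrate charged

Turn the capture agent first. Reckon 10.0 % for the new flask as s = c(capture agent)/c(substrate), the capture share: the part of the substrate charged that the capture agent, taken as limiting reagent of the loss, can carry out of sight at one unit each. Then test this share on the gap left by substrate, target and open intermediate together, taken over the last two readings of each run: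

beta: s = 13.9 %, gap 14.0 %
eta: s = 22.2 %, gap 20.5 %

Note what the capture agent does between these runs: at 6.00 d the target reads 50 % in beta and 48 % in eta, close for readings with a scatter of 1.5 percentage points, while the open intermediate reads 37 % and 33 %. So charge the capture share to the open intermediate.

Turn substrate and partner next: the new flask keeps the substrate and partner charges of both runs, so carry over the mean of the two target readings at 6.00 d, 49.0 %. Turn the time last: in beta the open intermediate reads 36 % at 4.00 d and 37 % at 6.00 d, and the substrate already reads 0 % at 0.500 d, so expect rest by 10 d.

open intermediate = whole charge − target − s = 41.0 %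

The forecast, made from the same runs, says all of the substrate has reacted, with 99.5 % of the substrate gone, target 50 % and open intermediate 40 %, holding that “each capture agent takes one substrate unit into an unseen product”. It stands one point from my reckoning on the target and one point from it on the open intermediate.

In the new flask all of the substrate has reacted, with 100 % of the substrate gone, target 49.3 % and open intermediate 40.7 %.

substrate → open intermediate (k = 0.101 min⁻¹); partner → second intermediate (k = 0.0537 min⁻¹); open intermediate + second intermediate → target (k = 8.27 × 10⁻⁴ L mol⁻¹ min⁻¹); 2 second intermediate → homo product (k = 5.13 × 10⁻⁴ L mol⁻¹ min⁻¹); open intermediate + capture agent → trapped intermediate (k = 0.00126 L mol⁻¹ min⁻¹) At 10.0 d the new flask holds 10.0 % of the substrate charged as trapped intermediate, level with the capture share of 10.0 %, and its capture agent stands at 0 % of its charge. Put the share to a neighbour flask with 1.1 M of substrate: the same capture agent over less substrate gives s = 16.4 %, and that neighbour flask ends with 16.3 % of trapped intermediate.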